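**Retrosynthetic overview**
1. The C3 angelate and the C9 (E)-3-methylpent-2-enoate are attached last, from two acyl donors made separately (a Yamaguchi mixed anhydride and an acid chloride).
2. The C7 isopropenyl group comes from the C7 enolate and separately made (trimethylsilyl)acetone (aldol, then Peterson elimination).
3. The 9α-oxygen and the trans ring fusion come from a Δ9(10)-8-enone: Li/NH3 reduction, silyl enol ether, Rubottom oxidation.
4. The ring A substituents (3α-O, 4β-Me) come from the C4 ketone of (S)-Wieland–Miescher ketone: enol triflate, methyl coupling, face-selective hydroboration, with the enone masked as a dithiolane.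
5. Ring order: ring A is bought (2-methylcyclohexane-1,3-dione); ring B is closed onto it by the L-proline-mediated intramolecular aldol condensation of the methyl vinyl ketone adduct, which sets C5 and, through it, every other centre.

Assumption: locants are eremophilane-type (ring A = C1–C5 and C10, ring B = C5–C10, C14 = methyl on C5, C15 = methyl on C4, C11–C13 = isopropenyl on C7), β is the face of the C5 methyl, and the target is read as 3R,4R,5R,7S,9S,10R with a trans ring fusion.

**Route**

Step 1
Reactants: 1 2-methylcyclohexane-1,3-dione; 2 methyl vinyl ketone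
Product: 5 (S)-Wieland–Miescher ketone, via triketone 3 (not isolated), via ketol 4 (not isolated)
Conditions: L-proline (35 mol %), DMSO, 35 °C, 90 h; recrystallised from hexane/ethyl acetate to ≥98% ee
Reagents that add atoms: none
Why: One-pot Robinson annulation in which the Michael adduct 3 is closed to ring B by the L-proline enamine intramolecular aldol (Hajos–Parrish–Eder–Sauer–Wiechert reaction), whose hydrogen-bonded transition state picks one of the two enantiotopic ring carbonyls and so sets the quaternary C5 as S before dehydration to the enone.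

Step 2
Reactants: 5 (S)-Wieland–Miescher ketone
Product: 6 C8-dithiolane ketone
Conditions: HSCH2CH2SH (1.1 equiv), p-toluenesulfonic acid (cat.), AcOH, rt, 4 h
Reagents that add atoms: ethane-1,2-dithiol, SCCS
Why: Chemoselective thioketalisation, in which the conjugated C8 carbonyl reacts under acid in AcOH while the neopentyl C4 ketone and the position of the C9=C10 bond are left untouched; no stereocentre is affected.

Step 3
Reactants: 6 C8-dithiolane ketone
Product: 8 C4 enol triflate, via potassium enolate 7 (not isolated)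
Conditions: KN(SiMe3)2 (1.2 equiv), THF, −78 °C; PhNTf2 (1.2 equiv), −78 → 0 °C
Reagents that add atoms: N-phenylbis(trifluoromethanesulfonimide), O=S(=O)(N(c1ccccc1)S(=O)(=O)C(F)(F)F)C(F)(F)F
Why: Enol triflate formation, regiospecific because the C4 ketone can only enolise toward C3 (C5 is quaternary) and the thioketal has no acidic position.

Step 4
Reactants: 8 C4 enol triflate
Product: 9 4-methyl-3,9-diene dithiolane
Conditions: MeMgBr (1.5 equiv), Fe(acac)3 (5 mol %), THF/NMP, −30 → 0 °C
Reagents that add atoms: methylmagnesium bromide, C[Mg]Br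
Why: Iron-catalysed Kumada-type cross-coupling of an alkenyl triflate with a Grignard reagent puts in the C15 methyl with the C3=C4 double bond fixed in place.

Step 5
Reactants: 9 4-methyl-3,9-diene dithiolane
Product: 11 3α-alcohol dithiolane, via alkylborane 10 (not isolated)
Conditions: BH3·THF (2.0 equiv), THF, 0 °C → rt, 3 h; 3 M NaOH, 30% H2O2, 0 °C, 30 min
Reagents that add atoms: hydrogen peroxide, OO
Why: Brown hydroboration–oxidation, in which borane adds syn and anti-Markovnikov to C3=C4 from the α face opposite the axial C5 methyl (H to C4, so C15 ends 4β and cis to C14; O to C3α), while the C9=C10 bond between the spiro-dithiolane and the ring fusion is too hindered to compete.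

Step 6
Reactants: 11 3α-alcohol dithiolane
Product: 12 TBS ether dithiolane
Conditions: TBSCl (1.5 equiv), imidazole (3 equiv), DMF, rt → 40 °C
Reagents that add atoms: tert-butyldimethylsilyl chloride, CC(C)(C)[Si](C)(C)Cl
Why: Corey silylation of the equatorial secondary alcohol gives an ether that survives dissolving metal, amide base and peracid; the configuration at C3 is retained.

Step 7
Reactants: 12 TBS ether dithiolane
Product: 13 TBS enone
Conditions: MeI (10 equiv), CaCO3 (3 equiv), MeCN/H2O 4:1, 50 °C
Reagents that add atoms: water, O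
Why: Alkylative hydrolysis of the dithiolane (S-methylation, opening to the allylic thionium ion, capture by water) returns the enone under near-neutral conditions that spare the silyl ether.

Step 8
Reactants: 13 TBS enone
Product: 15 TMS enol ether, via lithium enolate 14 (not isolated)
Conditions: Li (2.5 equiv), NH3(l)/THF, t-BuOH (1.0 equiv), −78 °C (13 added to the blue solution); isoprene; NH3 removed; TMSCl/Et3N (1:1, 5 equiv), THF, −78 → 0 °C
Reagents that add atoms: chlorotrimethylsilane, C[Si](C)(C)Cl
Why: Birch-type dissolving-metal reduction of the enone followed by Stork enolate trapping, in which axial protonation at C10 gives the trans ring fusion (10α-H, anti to the C5 methyl) and the enolate is fixed regiospecifically as the C8=C9 silyl enol ether.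

Step 9
Reactants: 15 TMS enol ether
Product: 17 9α-silyloxy ketone, via silyloxy epoxide 16 (not isolated)
Conditions: mCPBA (1.05 equiv), hexane, −15 °C → rt, 2 h; filtered through Celite
Reagents that add atoms: 3-chloroperbenzoic acid, OOC(=O)c1cccc(Cl)c1
Why: Rubottom oxidation, in which the peracid epoxidises the enol ether from the α face (the β face of C9 is 1,3-diaxial to the C5 methyl) and 1,4-silyl migration of the opened epoxide gives the equatorial 9α-OTMS ketone.

Step 10
Reactants: 18 (trimethylsilyl)methylmagnesium chloride; 19 acetic anhydride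
Product: 20 (trimethylsilyl)acetone
Conditions: 18 (1 M in Et2O) added to 19 (3 equiv), Et2O, −78 °C; aq. NH4Cl; distilled
Reagents that add atoms: none
Why: Acylation of a Grignard reagent by an anhydride at low temperature stops at the ketone because the tetrahedral adduct survives until work-up.

Step 11
Reactants: 17 9α-silyloxy ketone; 20 (trimethylsilyl)acetone
Product: 23 9α-hydroxy-7α-isopropenyl ketone, via lithium enolate 21 (not isolated), via hydroxysilane adduct 22 (not isolated)
Conditions: LiN(i-Pr)2 (1.1 equiv), THF, −78 °C; CeCl3 (1.2 equiv), −78 °C; 20 (1.5 equiv), −78 °C; AcOH, −78 °C; crude adduct: CF3CO2H (3 equiv), CH2Cl2, 0 °C, 30 min; aq. NaHCO3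
Reagents that add atoms: none
Why: Kinetic α′-deprotonation at C7 (the C9–H next to the silyloxy group is not removed), cerium-enolate aldol addition to the silyl ketone and acid-induced Peterson elimination give the isopropenyl group regiospecifically as the terminal alkene, the side chain entering anti to the C5 methyl to give the equatorial and thermodynamically preferred 7α epimer, and the acid also frees the 9-OH.

Step 12
Reactants: 24 ethyl but-2-ynoate
Product: 26 ethyl (E)-3-methylpent-2-enoate, via alkenylcopper 25 (not isolated)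
Conditions: EtMgBr (1.2 equiv), CuBr·SMe2 (1.2 equiv), THF, −78 °C, 1 h; 24, −78 °C, 2 h; MeOH, −78 °C
Reagents that add atoms: ethylmagnesium bromide, CC[Mg]Br
Why: Syn carbocupration of the ynoate places ethyl and copper on the same side of the new double bond, and protonation at −78 °C with retention leaves the ester cis to the methyl group, i.e. the E enoate.

Step 13
Reactants: 26 ethyl (E)-3-methylpent-2-enoate
Product: 28 (E)-3-methylpent-2-enoic acid, via lithium carboxylate 27 (not isolated)
Conditions: LiOH·H2O (2 equiv), THF/MeOH/H2O, rt; 1 M HCl to pH 2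
Reagents that add atoms: lithium hydroxide, [Li+].[OH-]
Why: Saponification by acyl–oxygen cleavage at room temperature, which does not disturb the trisubstituted double-bond geometry.

Step 14
Reactants: 28 (E)-3-methylpent-2-enoic acid
Product: 29 (E)-3-methylpent-2-enoyl chloride
Conditions: (COCl)2 (1.2 equiv), N,N-dimethylformamide (cat.), CH2Cl2, 0 °C → rt; bulb-to-bulb distillation
Reagents that add atoms: oxalyl chloride, ClC(=O)C(Cl)=O
Why: Vilsmeier-type chlorination of the acid under neutral conditions keeps the E geometry.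

Step 15
Reactants: 23 9α-hydroxy-7α-isopropenyl ketone; 29 (E)-3-methylpent-2-enoyl chloride
Product: 30 C9 ester TBS ether
Conditions: 29 (1.5 equiv), pyridine (3 equiv), 4-dimethylaminopyridine (10 mol %), CH2Cl2, 0 °C → rt
Reagents that add atoms: none
Why: Nucleophile-catalysed acylation of the only free hydroxyl (equatorial 9α-OH) with a weak base at low temperature, which avoids vinylketene formation and leaves C9 and C7 unchanged.

Step 16
Reactants: 30 C9 ester TBS ether
Product: 31 C9 ester 3α-alcohol
Conditions: HF·pyridine, THF/pyridine, 0 °C → rt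
Reagents that add atoms: none
Why: Fluoride-mediated desilylation under mildly acidic conditions frees the 3α-OH without touching the enoate, the α-acyloxy ketone or the β,γ-alkene.

Step 17
Reactants: 32 methyl 2-[bis(2,2,2-trifluoroethoxy)phosphoryl]propanoate; 33 acetaldehyde
Product: 35 methyl angelate, via potassium phosphonate 34 (not isolated)
Conditions: KN(SiMe3)2 (1.0 equiv), 18-crown-6 (3 equiv), THF, −78 °C; MeCHO (1.5 equiv), −78 °C, 1 h
Reagents that add atoms: none
Why: Still–Gennari variant of the Horner–Wadsworth–Emmons olefination, in which the electron-poor phosphonate makes elimination fast and kinetically controlled and so gives the Z (angelate) trisubstituted enoate.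

Step 18
Reactants: 35 methyl angelate
Product: 37 angelic acid, via lithium angelate 36 (not isolated)
Conditions: LiOH·H2O (2 equiv), THF/H2O 3:1, rt; 1 M HCl, 0 °C
Reagents that add atoms: lithium hydroxide, [Li+].[OH-]
Why: Saponification at room temperature, well below the conditions that isomerise angelate to tiglate.

Step 19
Reactants: 37 angelic acid
Product: 38 angelic 2,4,6-trichlorobenzoic anhydride
Conditions: 2,4,6-trichlorobenzoyl chloride (1.0 equiv), Et3N (1.1 equiv), THF, rt, 2 h; salt filtered off, filtrate concentrated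
Reagents that add atoms: 2,4,6-trichlorobenzoyl chloride, ClC(=O)c1c(Cl)cc(Cl)cc1Cl
Why: Yamaguchi mixed-anhydride formation without a nucleophilic catalyst, so the Z double bond is not isomerised.

Step 20
Reactants: 31 C9 ester 3α-alcohol; 38 angelic 2,4,6-trichlorobenzoic anhydride
Product: 39 CNP0301161.1
Conditions: 38 (3 equiv), toluene, 75 °C, 12 h
Reagents that add atoms: none
Why: Yamaguchi-type esterification, in which the alcohol attacks the unhindered angeloyl carbonyl of the mixed anhydride (the aryl carbonyl is shielded by two ortho chlorines) and O3 is acylated with retention at C3, without an acyl-transfer catalyst so that the angelate geometry and the C7 and C9 centres are kept.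

**Compound list**

1 | 2-methylcyclohexane-1,3-dione | CC1C(=O)CCCC1=O | starting material
2 | methyl vinyl ketone (but-3-en-2-one) | CC(=O)C=C | starting material
3 | 2-methyl-2-(3-oxobutyl)cyclohexane-1,3-dione (achiral triketone) | CC(=O)CCC1(C)C(=O)CCCC1=O | intermediate
4 | (4aS,8aS)-4a-hydroxy-8a-methyloctahydronaphthalene-1,6-dione (cis-fused ketol) | C1C[C@]2(C)C(=O)CCC[C@]2(O)CC1=O | intermediate
5 | (S)-Wieland–Miescher ketone, (8aS)-8a-methyl-3,4,8,8a-tetrahydronaphthalene-1,6(2H,7H)-dione | C1C[C@]2(C)C(=O)CCCC2=CC1=O | intermediate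
6 | (5S)-dithiolane ketone: spiro-1,3-dithiolane at C8 of 5, C4 ketone and C9=C10 kept | C1C[C@]2(C)C(=O)CCCC2=CC13SCCS3 | intermediate
7 | potassium C3=C4 enolate of 6 (5S) | C1C[C@]2(C)C([O-])=CCCC2=CC13SCCS3.[K+] | intermediate
8 | (5S)-C4 enol triflate (C3=C4–OTf, C9=C10, C8 dithiolane) | C1C[C@]2(C)C(OS(=O)(=O)C(F)(F)F)=CCCC2=CC13SCCS3 | intermediate
9 | (5R)-4,5-dimethyl-3,9(10)-diene, C8 dithiolane | C1C[C@]2(C)C(C)=CCCC2=CC13SCCS3 | intermediate
10 | (3R,4S,5R)-3α-boryl-4β,5β-dimethyl-Δ9(10)-octalin, C8 dithiolane (alkylborane) | C1C[C@]2(C)[C@@H](C)[C@H](B)CCC2=CC13SCCS3 | intermediate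
11 | (3R,4R,5R)-3α-hydroxy-4β,5β-dimethyl-Δ9(10)-octalin, C8 dithiolane | C1C[C@]2(C)[C@@H](C)[C@H](O)CCC2=CC13SCCS3 | intermediate
12 | (3R,4R,5R)-3α-(tert-butyldimethylsilyloxy)-4β,5β-dimethyl-Δ9(10)-octalin, C8 dithiolane | C1C[C@]2(C)[C@@H](C)[C@H](O[Si](C)(C)C(C)(C)C)CCC2=CC13SCCS3 | intermediate
13 | (3R,4R,5R)-3α-(tert-butyldimethylsilyloxy)-4β,5β-dimethyl-Δ9(10)-octalin-8-one, i.e. (4aR,5R,6R)-6-TBSO-4a,5-dimethyl-4,4a,5,6,7,8-hexahydronaphthalen-2(3H)-one | C1C[C@]2(C)[C@@H](C)[C@H](O[Si](C)(C)C(C)(C)C)CCC2=CC1=O | intermediate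
14 | lithium C8=C9 enolate, trans-fused (3R,4R,5S,10S; 10α-H) | C1C[C@]2(C)[C@@H](C)[C@H](O[Si](C)(C)C(C)(C)C)CC[C@H]2C=C1[O-].[Li+] | intermediate
15 | (3R,4R,5S,10S)-3α-TBSO-8-(trimethylsilyloxy)-4β,5β-dimethyl-trans-Δ8(9)-octalin | C1C[C@]2(C)[C@@H](C)[C@H](O[Si](C)(C)C(C)(C)C)CC[C@H]2C=C1O[Si](C)(C)C | intermediate
16 | (3R,4R,5R,8S,9S,10R)-8α,9α-epoxide of 15 (8β-OTMS) | C1C[C@]2(C)[C@@H](C)[C@H](O[Si](C)(C)C(C)(C)C)CC[C@H]2[C@@H]3O[C@]13O[Si](C)(C)C | intermediate
17 | (3R,4R,5R,9S,10R)-3α-TBSO-9α-(trimethylsilyloxy)-4β,5β-dimethyl-trans-decalin-8-one | C1C[C@]2(C)[C@@H](C)[C@H](O[Si](C)(C)C(C)(C)C)CC[C@H]2[C@H](O[Si](C)(C)C)C1=O | intermediate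
18 | (trimethylsilyl)methylmagnesium chloride | C[Si](C)(C)C[Mg]Cl | starting material
19 | acetic anhydride | CC(=O)OC(C)=O | starting material
20 | 1-(trimethylsilyl)propan-2-one, (trimethylsilyl)acetone | CC(=O)C[Si](C)(C)C | intermediate
21 | lithium C7=C8 enolate of 17 | C=1C[C@]2(C)[C@@H](C)[C@H](O[Si](C)(C)C(C)(C)C)CC[C@H]2[C@H](O[Si](C)(C)C)C=1[O-].[Li+] | intermediate
22 | 7α-[2-hydroxy-1-(trimethylsilyl)propan-2-yl] adduct of 17 (3R,4R,5R,7S,9S,10R; both C11 epimers) | C[Si](C)(C)CC(C)(O)[C@@H]1C[C@]2(C)[C@@H](C)[C@H](O[Si](C)(C)C(C)(C)C)CC[C@H]2[C@H](O[Si](C)(C)C)C1=O | intermediate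
23 | (3R,4R,5R,7S,9S,10R)-3α-TBSO-9α-hydroxy-7α-isopropenyl-4β,5β-dimethyl-trans-decalin-8-one | C=C(C)[C@@H]1C[C@]2(C)[C@@H](C)[C@H](O[Si](C)(C)C(C)(C)C)CC[C@H]2[C@H](O)C1=O | intermediate
24 | ethyl but-2-ynoate | CC#CC(=O)OCC | starting material
25 | ethyl (Z)-2-cuprio-3-methylpent-2-enoate (alkenylcopper, Cu cis to ethyl) | CCOC(=O)/C([Cu])=C(\C)CC | intermediate
26 | ethyl (E)-3-methylpent-2-enoate | CCOC(=O)/C=C(\C)CC | intermediate
27 | lithium (E)-3-methylpent-2-enoate | [Li+].[O-]C(=O)/C=C(\C)CC | intermediate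
28 | (E)-3-methylpent-2-enoic acid | OC(=O)/C=C(\C)CC | intermediate
29 | (E)-3-methylpent-2-enoyl chloride | ClC(=O)/C=C(\C)CC | intermediate
30 | (3R,4R,5R,7S,9S,10R)-3α-TBSO-9α-[(E)-3-methylpent-2-enoyloxy]-7α-isopropenyl-4β,5β-dimethyl-trans-decalin-8-one | C=C(C)[C@@H]1C[C@]2(C)[C@@H](C)[C@H](O[Si](C)(C)C(C)(C)C)CC[C@H]2[C@H](OC(=O)/C=C(\C)CC)C1=O | intermediate
31 | (3R,4R,5R,7S,9S,10R)-3α-hydroxy-9α-[(E)-3-methylpent-2-enoyloxy]-7α-isopropenyl-4β,5β-dimethyl-trans-decalin-8-one | C=C(C)[C@@H]1C[C@]2(C)[C@@H](C)[C@H](O)CC[C@H]2[C@H](OC(=O)/C=C(\C)CC)C1=O | intermediate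
32 | methyl 2-[bis(2,2,2-trifluoroethoxy)phosphoryl]propanoate | COC(=O)C(C)P(=O)(OCC(F)(F)F)OCC(F)(F)F | starting material
33 | acetaldehyde | CC=O | starting material
34 | potassium salt of phosphonate 32 | [K+].COC(=O)[C-](C)P(=O)(OCC(F)(F)F)OCC(F)(F)F | intermediate
35 | methyl angelate, methyl (Z)-2-methylbut-2-enoate | COC(=O)/C(C)=C\C | intermediate
36 | lithium angelate | [Li+].[O-]C(=O)/C(C)=C\C | intermediate
37 | angelic acid, (Z)-2-methylbut-2-enoic acid | OC(=O)/C(C)=C\C | intermediate
38 | angelic 2,4,6-trichlorobenzoic anhydride | O=C(OC(=O)c1c(Cl)cc(Cl)cc1Cl)/C(C)=C\C | intermediate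
39 | CNP0301161.1: (3R,4R,5R,7S,9S,10R)-3α-angeloyloxy-9α-[(E)-3-methylpent-2-enoyloxy]-7α-isopropenyl-4β,5β-dimethyl-trans-decalin-8-one | C=C(C)[C@@H]1C[C@]2(C)[C@@H](C)[C@H](OC(=O)/C(C)=C\C)CC[C@H]2[C@H](OC(=O)/C=C(\C)CC)C1=O | target

**Step count**

Total: 20 steps.
Longest linear sequence: 13 steps (steps 1–9, 11, 15, 16, 20, from 1 to 39). The side sequences are step 10 (20), steps 12–14 (29) and steps 17–19 (38).

**Steps most likely to fail, with fallbacks**

The first is step 5. Borane could also attack the C9=C10 bond, and the alkaline peroxide could oxidise sulfur. The fallback puts the ring A oxygen in before the methyl group. It sets out from 6 and comes back at 13. The potassium enolate 7 is hydroxylated at −78 °C with 2-(phenylsulfonyl)-3-phenyloxaziridine, anti to the C5 methyl, to give the 3α-hydroxy ketone F1. Silylation (TBSOTf, 2,6-lutidine) gives the silyl ether F2. Wittig methylenation of the C4 ketone (Ph3P=CH2 from Ph3PCH3Br and KOt-Bu, toluene, 90 °C) gives the exocyclic alkene F3. MeI/CaCO3 in aqueous MeCN unmasks the dienone F4. Hydrogenation of only the 1,1-disubstituted alkene (H2, RhCl(PPh3)3, benzene) from the α face then delivers the 4β-methyl enone 13.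

The second is step 11. The enolate may deprotonate (trimethylsilyl)acetone or attack its silicon instead of adding to the carbonyl. The fallback forms the C7–C11 bond by cross-coupling. It sets out from 17 and comes back at 23. The C7 enolate (LiN(SiMe3)2, toluene) is coupled with 2-bromopropene using Pd2(dba)3 and P(t-Bu)3 at rt, then quenched with AcOH at −78 °C so the alkene stays out of conjugation. This gives the isopropenyl silyloxy ketone F5. Citric acid in MeOH removes the trimethylsilyl group to give 23.

The third is step 20. Heating the hindered alcohol with the mixed anhydride may be slow, may isomerise angelate to tiglate, or may move the C11 alkene into conjugation. The fallback builds the Z double bond on the substrate at low temperature. It sets out from 31, with 32 as the phosphonate source, and comes back at 39. Me3SnOH in 1,2-dichloroethane at 80 °C cleaves the methyl ester of 32 to the phosphono acid F6. F6 is coupled to O3 of 31 (EDC·HCl, 4-dimethylaminopyridine, CH2Cl2) to give the phosphonate ester F7. Still–Gennari olefination of F7 with acetaldehyde (KN(SiMe3)2, 18-crown-6, THF, −78 °C) gives 39.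

**Further compounds**

F1 | step 5 | (3R,5S)-3α-hydroxy-5-methyl-Δ9(10)-octalin-4-one, C8 dithiolane | C1C[C@]2(C)C(=O)[C@H](O)CCC2=CC13SCCS3
F2 | step 5 | (3R,5S)-3α-(tert-butyldimethylsilyloxy)-5-methyl-Δ9(10)-octalin-4-one, C8 dithiolane | C1C[C@]2(C)C(=O)[C@H](O[Si](C)(C)C(C)(C)C)CCC2=CC13SCCS3
F3 | step 5 | (3R,5S)-3α-(tert-butyldimethylsilyloxy)-5-methyl-4-methylidene-Δ9(10)-octalin, C8 dithiolane | C1C[C@]2(C)C(=C)[C@H](O[Si](C)(C)C(C)(C)C)CCC2=CC13SCCS3
F4 | step 5 | (3R,5S)-3α-(tert-butyldimethylsilyloxy)-5-methyl-4-methylidene-Δ9(10)-octalin-8-one | C1C[C@]2(C)C(=C)[C@H](O[Si](C)(C)C(C)(C)C)CCC2=CC1=O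
F5 | step 11 | (3R,4R,5R,7S,9S,10R)-3α-TBSO-9α-(trimethylsilyloxy)-7α-isopropenyl-4β,5β-dimethyl-trans-decalin-8-one | C=C(C)[C@@H]1C[C@]2(C)[C@@H](C)[C@H](O[Si](C)(C)C(C)(C)C)CC[C@H]2[C@H](O[Si](C)(C)C)C1=O
F6 | step 20 | 2-[bis(2,2,2-trifluoroethoxy)phosphoryl]propanoic acid | OC(=O)C(C)P(=O)(OCC(F)(F)F)OCC(F)(F)F
F7 | step 20 | 3-O-{2-[bis(2,2,2-trifluoroethoxy)phosphoryl]propanoyl} derivative of 31 (both epimers at the phosphonate carbon) | C=C(C)[C@@H]1C[C@]2(C)[C@@H](C)[C@H](OC(=O)C(C)P(=O)(OCC(F)(F)F)OCC(F)(F)F)CC[C@H]2[C@H](OC(=O)/C=C(\C)CC)C1=O
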